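(The numbers were set for the occasion, and the outcome is calculated.)

Minutes were the unit I reckoned in for this flask.

    substrate + acid → weak acid + acid + target (k1 = 167 M⁻¹ s⁻¹)
    weak acid ⇌ conjugate base + acid, settled at all times (K2 = 2.5 × 10⁻⁷ M)
    substrate → weak acid + target (k3 = 5.06 × 10⁻⁴ s⁻¹)
    substrate + target → side product (k4 = 0.0110 M⁻¹ s⁻¹)
    substrate + weak acid ⇌ idle adduct, settled at all times (K5 = 2020 M⁻¹)

substrate 0.010 M; acid 0.0100 mM; time 12 min

* part of the substrate that has reacted at 12 min
* pH of the solution at 12 min

I joined the charged acid and step 3 into one pseudo-first-order rate, 0.131 min⁻¹. Each turnover made a weak acid. At the start nearly all of it should bind a second substrate as idle adduct, because the binding constant times the charge stood far above one. So I let two substrates go per turnover. I called the time in which free substrate falls by a factor e, at that loss and the charged acid, the capture clock: 3.83 min.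

Over the run this reckoning left 0.436 mM of free substrate, so I computed that remainder and took c as 95.6%. I set side product and conjugate base aside as small, so my balance of the charge counted free substrate, free weak acid and two substrates per adduct. It gave 3.47 mM of free weak acid. With the charged acid added, I reckoned acid at 0.0349 mM, so I put the pH at 4.46.

The weak link was the two per turnover. Differentiating the balance gave 0.311 substrates per turnover at my end point. With my final acid, the loss there was 0.118 min⁻¹, slower than the clock's 0.261 min⁻¹. Running the last clock span at that rate lowered c to 92.5%. But my final acid gave a faster turnover than the charged acid, which pushed the other way earlier, so I kept my figure and took this as the margin.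

The forecast said 95.3% and 4.47, on the ground that “The adduct holds back most of the weak acid early, so autocatalysis is weak at first.”

The flask gave 95.2% and 4.47. Idle adduct still held 31.2% of the charge at 12.0 min, and that part can come back. The capture clock gave 79.1% at 6.00 min, when the flask had used 84.3%. For the neighbouring flask read at 3.0 min, the clock gave 54.3%, and that flask read 58.6%.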